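**Plan**
- Retrosynthesis, in order: the C8 ester C–O bond (8β-alcohol + epoxyangelic acid), the C1/C10 oxirane, the lactone (C6,C12-diol), C5–H (enol triflate), then the key retro-[3,3] step that breaks C2–C3 and re-forms C5–C10, then C4–C5 (alkenyl-metal addition), C10–C1 (α-vinylation) and the C6, C8, C12 oxygens, back to (R)-carvone.
- Enabling feature: oxirane carbons C10, C1 and alkene carbons C4, C5 of the ten-membered ring are linked through C2–C3 as a 1,5-diene (C10=C1–C2–C3–C4=C5), so a cyclohexane made of C5–C10 opens across C5–C10 when C2–C3 is made.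
- Forward ring order: six-membered ring of carvone (C5–C10), then the ten-membered ring by ring expansion (step 19), then the γ-lactone (step 24), then the oxirane (step 30); the acyl oxirane is made separately (steps 26–28).
- Stereochemistry: C7 from (R)-carvone; C8 by singlet-oxygen addition anti to the side chain, later epimerised by oxidation and hindered-hydride reduction; C10, C6, C5 by substrate control on a locked chair; C3 from the Z enol ether through the chair [3,3] shift; C1/C10 by peripheral epoxidation; the acid by Sharpless epoxidation.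

Key step: step 19

Remark on numbering: all intermediates carry the germacrane numbers of the target (C5–C10 = ring carbons of carvone, C5 its carbonyl carbon; C11–C13 side chain; C14, C15 methyl groups). β is the ring face that carries the C7 side chain, α the other face. PMB = 4-methoxybenzyl, MOM = methoxymethyl, TBS = tert-butyldimethylsilyl, TMS = trimethylsilyl.
Assumption: the SMILES is read as the (1R,3S,6R,7R,8R,10R) compound (1β,10α-epoxide, 3β-benzoate, 8β-ester, 6α,12-olide) with a (2R,3R)-2,3-dimethyloxirane-2-carbonyl group.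
Remark on C8: O8 enters trans to the side chain (8α, equatorial) and stays so while C10, C6 and C5 are built, because an axial 8β group would shield the β-face of C10 in step 7; it is epimerised in steps 15–17.

**Step 1**
Reactants: 1 (R)-carvone
Product: 2 10-chlorocarvone
Conditions: Ca(OCl)2, CO2 (s), CH2Cl2/H2O, 0 °C
Reagents that add atoms: calcium hypochlorite, [Ca+2].[O-]Cl.[O-]Cl (chlorine)
Why: Ene-type allylic chlorination by HOCl attacks only the electron-rich side-chain alkene (the enone alkene is deactivated) and shifts the double bond onto the equivalent methylene terminus, so C12 is functionalised and the C7 stereocentre is untouched.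

**Step 2**
Reactants: 2 10-chlorocarvone
Product: 4 10-hydroxycarvone, via allylic acetate 3 (not isolated)
Conditions: KOAc, Bu4NI (cat.), DMF, 50 °C; then MeOH, K2CO3 (cat.), 0 °C → rt
Reagents that add atoms: potassium acetate, CC(=O)[O-].[K+] (one oxygen stays as O12)
Why: SN2 displacement of the primary allylic chloride by acetate followed by mild transesterification frees the primary allylic alcohol without touching the enone.

**Step 3**
Reactants: 4 10-hydroxycarvone
Product: 5 12-O-MOM enone
Conditions: MOMCl, i-Pr2NEt, CH2Cl2, 0 °C → rt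
Reagents that add atoms: chloromethyl methyl ether, COCCl
Why: O-alkylation of the primary alcohol gives an acetal that survives the hydride, organometallic and strongly basic steps ahead.

**Step 4**
Reactants: 5 12-O-MOM enone
Product: 7 TMS dienol ether (5-silyloxy-5(10),8-diene), via bromomagnesium dienolate 6 (not isolated)
Conditions: MeMgBr, FeCl3 (cat.), Et2O, −20 °C; then Me3SiCl, Et3N, DMPU, −20 °C → rt
Reagents that add atoms: chlorotrimethylsilane, C[Si](C)(C)Cl
Why: The iron-catalysed MeMgBr base (Kharasch reagent) removes the γ-hydrogen at C8 instead of adding to the carbonyl or enolising towards C6, and O-silylation of the through-conjugated dienolate gives the s-cis 1-silyloxy-1,3-diene.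

**Step 5**
Reactants: 7 TMS dienol ether
Product: 10 8α-hydroxy enone (4S,5R in cyclohexenone numbering), via silyloxy endoperoxide 8 (not isolated), via 8α-hydroperoxy enone 9 (not isolated)
Conditions: O2, hν, tetraphenylporphyrin (cat.), CH2Cl2, −78 °C; then MeOH, PPh3, −78 °C → rt
Reagents that add atoms: dioxygen, O=O (one oxygen stays as O8)
Why: Singlet oxygen adds in a [4+2] cycloaddition across C5 and C8 of the cyclic diene from the face anti to the C7 side chain, methanolysis of the silyl peroxyketal opens it to the γ-hydroperoxy enone and PPh3 reduces the O–O bond, so oxygen ends up only at C8 and trans to the side chain.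

**Step 6**
Reactants: 10 8α-hydroxy enone
Product: 11 8α-OTBS enone
Conditions: t-BuMe2SiCl, imidazole, DMF, rt
Reagents that add atoms: tert-butyldimethylsilyl chloride, CC(C)(C)[Si](C)(C)Cl
Why: Imidazole-catalysed silylation protects the equatorial allylic alcohol as a robust ether for the enolate chemistry that follows.

**Step 7**
Reactants: 11 8α-OTBS enone
Product: 13 aldol (10β-(1-hydroxyethyl)-10α-methyl ketone; carbinol epimers), via lithium enolate 12 (not isolated)
Conditions: LiBH(s-Bu)3, THF, −78 °C; then MeCHO, −78 °C; H2O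
Reagents that add atoms: acetaldehyde, CC=O
Why: Conjugate hydride addition to the β-unsubstituted enone gives the C5–C10 enolate regiospecifically, and its aldol reaction (reductive aldol) occurs by axial attack on the β-face of the half-chair with equatorial C7 and C8 substituents, the sense known for the dihydrocarvone enolate, so the new two-carbon unit on quaternary C10 is cis to the side chain and the methyl group is α.

**Step 8**
Reactants: 13 aldol
Product: 14 10β-vinyl-10α-methyl ketone (8α-OTBS)
Conditions: MeO2CN(−)SO2N(+)Et3 (Burgess reagent), toluene, 70 °C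
Reagents that add atoms: none
Why: Syn-elimination of the sulfamate can only take a hydrogen from the methyl group because C10 is quaternary, so the C1=C2 vinyl group forms from both carbinol epimers without conjugation or skeletal change.

**Step 9**
Reactants: 14 vinyl ketone
Product: 16 6α-hydroxy ketone, via sodium enolate 15 (not isolated)
Conditions: NaN(SiMe3)2, THF, −78 °C; then 2-(phenylsulfonyl)-3-phenyloxaziridine, −78 °C
Reagents that add atoms: 2-(phenylsulfonyl)-3-phenyloxaziridine, O=S(=O)(N1OC1c1ccccc1)c1ccccc1 (oxygen)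
Why: Only the C5–C6 enolate can form because C10 is quaternary, and Davis oxidation delivers oxygen anti to the adjacent C7 side chain to give the equatorial 6α-alcohol, which is also the thermodynamically preferred epimer.

**Step 10**
Reactants: 16 6α-hydroxy ketone
Product: 17 6α-OMOM ketone
Conditions: MOMCl, i-Pr2NEt, Bu4NI (cat.), CH2Cl2, 0 °C → rt
Reagents that add atoms: chloromethyl methyl ether, COCCl
Why: Acetal protection of the α-ketol under non-enolising conditions gives a chelating ether at O6 that cannot migrate, whereas a silyl group there would shift to the neighbouring alkoxide or enolate oxygen in the key step.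

**Step 11**
Reactants: 18 4-methoxybenzyl alcohol
Product: 19 allyl 4-methoxybenzyl ether
Conditions: allyl bromide, KOH, Bu4NI (cat.), THF, rt
Reagents that add atoms: allyl bromide, C=CCBr
Why: Williamson etherification of the benzylic alcohol with a reactive allylic halide.

**Step 12**
Reactants: 19 allyl 4-methoxybenzyl ether
Product: 20 (Z)-prop-1-enyl 4-methoxybenzyl ether
Conditions: KOt-Bu (cat.), DMSO, rt → 50 °C
Reagents that add atoms: none
Why: Base-mediated allyl to propenyl ether isomerisation runs through the oxygen-coordinated cis allyl anion and therefore gives the Z enol ether.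

**Step 13**
Reactants: 20 (Z)-propenyl PMB ether
Product: 22 (Z)-2-bromoprop-1-enyl 4-methoxybenzyl ether, via vicinal dibromide 21 (not isolated)
Conditions: Br2, CH2Cl2, −78 °C; then DBU, −78 °C → rt
Reagents that add atoms: bromine, BrBr
Why: Anti addition of bromine and anti elimination of HBr from the α-bromo ether (C1–Br, C2–H) place bromine cis to oxygen, which is also the favoured geometry of β-halo enol ethers; any E isomer is removed by chromatography.

**Step 14**
Reactants: 17 6α-OMOM ketone; 22 Z-bromo enol ether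
Product: 25 cis-dialkenyl carbinol (5α-OH; 5β-[(Z)-1-methyl-2-(PMB-oxy)vinyl]; 8α-OTBS), via alkenyllithium 23 (not isolated), via alkenylcerium dichloride 24 (not isolated)
Conditions: 22, t-BuLi (2 equiv), Et2O, −78 °C; CeCl3, THF, −78 °C; then 17, −78 → −40 °C
Reagents that add atoms: none
Why: Bromine–lithium exchange with retention gives the alkenyllithium with lithium cis to oxygen, which cannot undergo anti β-elimination, and its weakly basic cerium derivative adds to the α-alkoxy ketone under Cram-chelate control along the equatorial trajectory of the locked chair, so the new alkenyl group is equatorial and cis to the axial 10β-vinyl group and the hydroxyl is 5α, cis to O6.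

**Step 15**
Reactants: 25 carbinol
Product: 26 5α,8α-diol
Conditions: Bu4NF, THF, 0 °C → rt
Reagents that add atoms: none
Why: Fluoride cleaves the secondary silyl ether while the acetals, the PMB enol ether and the tertiary alcohol are inert.

**Step 16**
Reactants: 26 5α,8α-diol
Product: 27 8-ketone
Conditions: Dess–Martin periodinane, NaHCO3, CH2Cl2, 0 °C → rt
Reagents that add atoms: none
Why: Buffered Dess–Martin oxidation converts the only secondary alcohol into the ketone and leaves the tertiary allylic alcohol and the acid-sensitive enol ether untouched.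

**Step 17**
Reactants: 27 8-ketone
Product: 28 5α,8β-diol
Conditions: LiBH(s-Bu)3, THF, −78 °C
Reagents that add atoms: none
Why: The bulky hydride attacks the C8 carbonyl along the equatorial trajectory because the axial approach on the β-face is blocked by the axial 10β-vinyl group, which gives the axial 8β-alcohol cis to the C7 side chain as the target requires.

**Step 18**
Reactants: 28 5α,8β-diol
Product: 29 oxy-Cope precursor (8β-OTBS; free 5α-OH)
Conditions: t-BuMe2SiOSO2CF3, 2,6-lutidine, CH2Cl2, −78 °C
Reagents that add atoms: tert-butyldimethylsilyl triflate, CC(C)(C)[Si](C)(C)OS(=O)(=O)C(F)(F)F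
Why: The silyl triflate with a hindered base silylates the axial secondary alcohol at low temperature, while the tertiary C5 hydroxyl needed for the key step is too hindered to react.

**Step 19**
Reactants: 29 oxy-Cope precursor
Product: 32 ten-membered enol triflate (C5–OTf; ring-cis C4=C5; 1(10)E; 3S-OPMB), via potassium alkoxide 30 (not isolated), via potassium enolate 31 (not isolated)
Conditions: KH, 18-crown-6, THF, 0 °C → rt; then PhNTf2, −78 → 0 °C
Reagents that add atoms: N-phenylbis(trifluoromethanesulfonimide), O=S(=O)(N(c1ccccc1)S(=O)(=O)C(F)(F)F)C(F)(F)F (CF3SO2 group)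
Why: KH/18-crown-6 gives the naked alkoxide 30, which undergoes a concerted, charge-accelerated [3,3] sigmatropic shift that forms C2–C3 while breaking C5–C10; the closest known reaction type is the anionic oxy-Cope ring expansion of cis-1,2-dialkenylcyclohexanols to cyclodec-5-enone enolates with O-trapping. The ten-membered ring is not closed end to end but arises by four-atom enlargement of the cyclohexane (both reacting alkenes exocyclic to the six-membered ring, the breaking bond endocyclic), so no macrocyclisation entropy is paid. The cyclohexane chair with equatorial C6 and C7 substituents holds O5 and the C10 vinyl group axial and antiperiplanar, and in the chair-shaped six-atom array built on it C6 is axial and C9 equatorial, which gives the ring-cis C4=C5 enolate 31 and the 1(10)E alkene, whereas the other chair needs two syn-diaxial contacts and a boat would give the Z,Z or E,E diene. The one new stereocentre, C3, is set by suprafacial bonding of C2 to the face of C3=C4 from which C10 departs, so the Z enol ether (PMB-oxy axial on the array) gives 3S. The step needs chair over boat and the correct chair, secured by the cis-dialkenyl arrangement and the equatorial C6/C7 groups, and it needs the β-alkoxy enolate intercepted before it expels the C3 alkoxide, secured by low-temperature triflation, which also freezes the enolate geometry.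

**Step 20**
Reactants: 32 enol triflate
Product: 33 1(10)E,4Z-diene (C5–H)
Conditions: Pd(OAc)2 (cat.), PPh3, HCO2H, n-Bu3N, DMF, 60 °C
Reagents that add atoms: none
Why: Palladium-catalysed formate reduction of the enol triflate (oxidative addition, decarboxylation of the formate, reductive elimination) replaces OTf by H with retention of alkene geometry.

**Step 21**
Reactants: 33 diene
Product: 34 3β-alcohol (3S)
Conditions: DDQ, CH2Cl2/pH 7 buffer, 0 °C
Reagents that add atoms: none
Why: Oxidative PMB cleavage through the benzylic oxocarbenium ion frees the C3 hydroxyl without acid and leaves the MOM and silyl ethers and the diene intact.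

**Step 22**
Reactants: 34 3β-alcohol
Product: 35 3β-benzoate
Conditions: PhCOCl, pyridine, DMAP (cat.), CH2Cl2, 0 °C → rt
Reagents that add atoms: benzoyl chloride, O=C(Cl)c1ccccc1
Why: DMAP-catalysed acylation of the secondary allylic alcohol installs the benzoate with retention at C3.

**Step 23**
Reactants: 35 3β-benzoate
Product: 36 6α,12-diol
Conditions: MgBr2·OEt2, n-BuSH, Et2O, rt
Reagents that add atoms: none
Why: MgBr2 activates both MOM acetals and the thiol captures the methoxymethyl cation, a mild Lewis-acid/soft-nucleophile cleavage that spares the silyl ether, the benzoate and the acid-sensitive 1(10),4-diene.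

**Step 24**
Reactants: 36 6α,12-diol
Product: 39 α-methylene γ-lactone (8β-OTBS), via hydroxy enal 37 (not isolated), via lactol 38 (not isolated)
Conditions: TEMPO (cat.), PhI(OAc)2, CH2Cl2, rt
Reagents that add atoms: none
Why: The oxoammonium oxidant oxidises the primary allylic alcohol much faster than a secondary one, the enal is trapped by the C6 hydroxyl as a five-membered lactol, and this is oxidised on to the lactone, trans-fused because C6 and C7 keep their configurations.

**Step 25**
Reactants: 39 lactone silyl ether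
Product: 40 8β-hydroxy lactone
Conditions: HF·pyridine, pyridine, THF, 0 °C → rt
Reagents that add atoms: none
Why: Buffered HF·pyridine removes the secondary TBS ether without opening the lactone, cleaving the benzoate or adding to the α-methylene group.

**Step 26**
Reactants: 41 angelic acid
Product: 42 (Z)-2-methylbut-2-en-1-ol
Conditions: LiAlH4, Et2O, 0 °C → rt
Reagents that add atoms: none
Why: Hydride reduction of the carboxylic acid gives the allylic alcohol without isomerising the Z double bond.

**Step 27**
Reactants: 42 (Z)-2-methylbut-2-en-1-ol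
Product: 43 [(2S,3R)-2,3-dimethyloxiran-2-yl]methanol
Conditions: Ti(Oi-Pr)4, L-(+)-diethyl tartrate, t-BuOOH, 4 Å molecular sieves, CH2Cl2, −20 °C
Reagents that add atoms: tert-butyl hydroperoxide, CC(C)(C)OO (oxygen)
Why: In the Sharpless asymmetric epoxidation the L-(+)-tartrate titanium complex delivers oxygen to the face of the allylic alcohol that gives the (2S,3R)-epoxy alcohol, and syn addition keeps the two methyl groups trans.

**Step 28**
Reactants: 43 epoxy alcohol
Product: 44 (2R,3R)-2,3-dimethyloxirane-2-carboxylic acid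
Conditions: RuCl3 (cat.), NaIO4, MeCN/EtOAc/H2O, 0 °C → rt
Reagents that add atoms: water, O (second carboxyl oxygen)
Why: Catalytically generated ruthenium tetroxide oxidises the primary alcohol through the aldehyde hydrate to the glycidic acid without touching the oxirane, and the C2 descriptor changes to R only through the change in substituent priority.

**Step 29**
Reactants: 40 8β-hydroxy lactone; 44 epoxy acid
Product: 46 8β-(epoxyangeloyloxy) diene lactone, via mixed anhydride 45 (not isolated)
Conditions: 44, 2,4,6-Cl3C6H2COCl, Et3N, toluene, rt; then 40, DMAP, toluene, rt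
Reagents that add atoms: none
Why: In the Yamaguchi esterification DMAP attacks the less hindered carbonyl of the mixed anhydride and the acylpyridinium acylates the hindered 8β-alcohol with retention at C8 and without opening the oxirane.

**Step 30**
Reactants: 46 diene lactone
Product: 47 CNP0324463.6
Conditions: m-CPBA, NaHCO3, CH2Cl2, 0 °C
Reagents that add atoms: 3-chloroperbenzoic acid, O=C(OO)c1cccc(Cl)c1 (oxygen)
Why: Prilezhaev epoxidation selects the electron-rich trisubstituted C1=C10 alkene over the 4,5-alkene (deactivated by two allylic acyloxy groups) and the electron-poor methylene lactone, and attack on the exposed outer face of the E alkene in the conformer with C14 on the β-face should give the 1β,10α-epoxide (1R,10R).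

**Compound list**
1 | (R)-carvone | CC1=CC[C@H](CC1=O)C(C)=C | starting material
2 | 10-chlorocarvone, (R)-5-(3-chloroprop-1-en-2-yl)-2-methylcyclohex-2-en-1-one | C=C(CCl)[C@H]1CC(=O)C(C)=CC1 | intermediate
3 | 10-acetoxycarvone (allylic acetate) | C=C(COC(C)=O)[C@H]1CC(=O)C(C)=CC1 | intermediate (not isolated)
4 | 10-hydroxycarvone, (R)-5-(3-hydroxyprop-1-en-2-yl)-2-methylcyclohex-2-en-1-one | C=C(CO)[C@H]1CC(=O)C(C)=CC1 | intermediate
5 | 12-O-MOM enone | C=C(COCOC)[C@H]1CC(=O)C(C)=CC1 | intermediate
6 | bromomagnesium dienolate of 5 (C5=C10, C8=C9) | C=C(COCOC)[C@H]1CC(O[Mg]Br)=C(C)C=C1 | intermediate (not isolated)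
7 | TMS dienol ether (5-trimethylsilyloxy-5(10),8-diene) | C=C(COCOC)[C@H]1CC(O[Si](C)(C)C)=C(C)C=C1 | intermediate
8 | 5α,8α-epidioxide of 7 (silyloxy endoperoxide) | C=C(COCOC)[C@H]1C[C@]2(O[Si](C)(C)C)OO[C@H]1C=C2C | intermediate (not isolated)
9 | 8α-hydroperoxy enone | C=C(COCOC)[C@H]1CC(=O)C(C)=C[C@@H]1OO | intermediate (not isolated)
10 | 8α-hydroxy enone, (4S,5R)-4-hydroxy-5-[3-(methoxymethoxy)prop-1-en-2-yl]-2-methylcyclohex-2-en-1-one | C=C(COCOC)[C@H]1CC(=O)C(C)=C[C@@H]1O | intermediate
11 | 8α-OTBS enone | C=C(COCOC)[C@H]1CC(=O)C(C)=C[C@@H]1O[Si](C)(C)C(C)(C)C | intermediate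
12 | lithium C5(10)-enolate of dihydro-11 | C=C(COCOC)[C@H]1CC([O-])=C(C)C[C@@H]1O[Si](C)(C)C(C)(C)C.[Li+] | intermediate (not isolated)
13 | aldol, 10β-(1-hydroxyethyl)-10α-methyl ketone (carbinol centre as mixture) | C=C(COCOC)[C@H]1CC(=O)[C@@](C)(C(C)O)C[C@@H]1O[Si](C)(C)C(C)(C)C | intermediate
14 | 10β-vinyl-10α-methyl ketone, 8α-OTBS | C=C(COCOC)[C@H]1CC(=O)[C@@](C)(C=C)C[C@@H]1O[Si](C)(C)C(C)(C)C | intermediate
15 | sodium C5(6)-enolate of 14 | C=C(COCOC)[C@H]1C=C([O-])[C@@](C)(C=C)C[C@@H]1O[Si](C)(C)C(C)(C)C.[Na+] | intermediate (not isolated)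
16 | 6α-hydroxy ketone | C=C(COCOC)[C@H]1[C@H](O)C(=O)[C@@](C)(C=C)C[C@@H]1O[Si](C)(C)C(C)(C)C | intermediate
17 | 6α-OMOM ketone | C=C(COCOC)[C@H]1[C@H](OCOC)C(=O)[C@@](C)(C=C)C[C@@H]1O[Si](C)(C)C(C)(C)C | intermediate
18 | 4-methoxybenzyl alcohol | COc1ccc(CO)cc1 | starting material
19 | allyl 4-methoxybenzyl ether | C=CCOCc1ccc(OC)cc1 | intermediate
20 | (Z)-prop-1-enyl 4-methoxybenzyl ether | C/C=C\OCc1ccc(OC)cc1 | intermediate
21 | 1,2-dibromopropyl 4-methoxybenzyl ether (racemic) | CC(Br)C(Br)OCc1ccc(OC)cc1 | intermediate (not isolated)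
22 | (Z)-2-bromoprop-1-enyl 4-methoxybenzyl ether (Br cis to O) | C/C(Br)=C/OCc1ccc(OC)cc1 | intermediate
23 | alkenyllithium from 22 (Li cis to O) | C/C([Li])=C/OCc1ccc(OC)cc1 | intermediate (not isolated)
24 | alkenylcerium dichloride from 23 | C/C([Ce](Cl)Cl)=C/OCc1ccc(OC)cc1 | intermediate (not isolated)
25 | cis-dialkenyl carbinol: 5α-OH, 5β-[(Z)-1-methyl-2-(PMB-oxy)vinyl], 6α-OMOM, 8α-OTBS, 10β-vinyl | C=C(COCOC)[C@H]1[C@H](OCOC)[C@@](O)(/C(C)=C\OCc2ccc(OC)cc2)[C@@](C)(C=C)C[C@@H]1O[Si](C)(C)C(C)(C)C | intermediate
26 | 5α,8α-diol | C=C(COCOC)[C@H]1[C@H](OCOC)[C@@](O)(/C(C)=C\OCc2ccc(OC)cc2)[C@@](C)(C=C)C[C@@H]1O | intermediate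
27 | 8-ketone | C=C(COCOC)[C@H]1[C@H](OCOC)[C@@](O)(/C(C)=C\OCc2ccc(OC)cc2)[C@@](C)(C=C)CC1=O | intermediate
28 | 5α,8β-diol | C=C(COCOC)[C@H]1[C@H](OCOC)[C@@](O)(/C(C)=C\OCc2ccc(OC)cc2)[C@@](C)(C=C)C[C@H]1O | intermediate
29 | oxy-Cope precursor: 28 as its 8β-TBS ether | C=C(COCOC)[C@H]1[C@H](OCOC)[C@@](O)(/C(C)=C\OCc2ccc(OC)cc2)[C@@](C)(C=C)C[C@H]1O[Si](C)(C)C(C)(C)C | intermediate
30 | potassium alkoxide of 29 | C=C(COCOC)[C@H]1[C@H](OCOC)[C@@]([O-])(/C(C)=C\OCc2ccc(OC)cc2)[C@@](C)(C=C)C[C@H]1O[Si](C)(C)C(C)(C)C.[K+] | intermediate (not isolated)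
31 | ten-membered potassium C4(5)-enolate (ring-cis), 1(10)E, 3S | C=C(COCOC)[C@H]1[C@H](OCOC)/C([O-])=C(/C)[C@@H](OCc2ccc(OC)cc2)C/C=C(\C)C[C@H]1O[Si](C)(C)C(C)(C)C.[K+] | intermediate (not isolated)
32 | ten-membered C5 enol triflate, ring-cis C4=C5, 1(10)E, 3S-OPMB, 6α-OMOM, 8β-OTBS | C=C(COCOC)[C@H]1[C@H](OCOC)/C(OS(=O)(=O)C(F)(F)F)=C(/C)[C@@H](OCc2ccc(OC)cc2)C/C=C(\C)C[C@H]1O[Si](C)(C)C(C)(C)C | intermediate
33 | 1(10)E,4Z-diene, 3β-OPMB | C=C(COCOC)[C@H]1[C@H](OCOC)/C=C(/C)[C@@H](OCc2ccc(OC)cc2)C/C=C(\C)C[C@H]1O[Si](C)(C)C(C)(C)C | intermediate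
34 | 3β-alcohol (3S) | C=C(COCOC)[C@H]1[C@H](OCOC)/C=C(/C)[C@@H](O)C/C=C(\C)C[C@H]1O[Si](C)(C)C(C)(C)C | intermediate
35 | 3β-benzoate | C=C(COCOC)[C@H]1[C@H](OCOC)/C=C(/C)[C@@H](OC(=O)c2ccccc2)C/C=C(\C)C[C@H]1O[Si](C)(C)C(C)(C)C | intermediate
36 | 6α,12-diol | C=C(CO)[C@H]1[C@H](O)/C=C(/C)[C@@H](OC(=O)c2ccccc2)C/C=C(\C)C[C@H]1O[Si](C)(C)C(C)(C)C | intermediate
37 | 6α-hydroxy C12 enal | C=C(C=O)[C@H]1[C@H](O)/C=C(/C)[C@@H](OC(=O)c2ccccc2)C/C=C(\C)C[C@H]1O[Si](C)(C)C(C)(C)C | intermediate (not isolated)
38 | 6α,12-lactol (C12 epimers) | C=C1C(O)O[C@@H]2/C=C(/C)[C@@H](OC(=O)c3ccccc3)C/C=C(\C)C[C@@H](O[Si](C)(C)C(C)(C)C)[C@@H]12 | intermediate (not isolated)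
39 | 3β-benzoyloxy-8β-(TBS-oxy)germacra-1(10)E,4Z,11(13)-trien-6α,12-olide | C=C1C(=O)O[C@@H]2/C=C(/C)[C@@H](OC(=O)c3ccccc3)C/C=C(\C)C[C@@H](O[Si](C)(C)C(C)(C)C)[C@@H]12 | intermediate
40 | 8β-hydroxy lactone | C=C1C(=O)O[C@@H]2/C=C(/C)[C@@H](OC(=O)c3ccccc3)C/C=C(\C)C[C@@H](O)[C@@H]12 | intermediate
41 | angelic acid | C/C=C(/C)C(=O)O | starting material
42 | (Z)-2-methylbut-2-en-1-ol | C/C=C(/C)CO | intermediate
43 | [(2S,3R)-2,3-dimethyloxiran-2-yl]methanol | OC[C@]1(C)O[C@@H]1C | intermediate
44 | (2R,3R)-2,3-dimethyloxirane-2-carboxylic acid | OC(=O)[C@]1(C)O[C@@H]1C | intermediate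
45 | mixed anhydride of 44 with 2,4,6-trichlorobenzoic acid | O=C(OC(=O)c1c(Cl)cc(Cl)cc1Cl)[C@]1(C)O[C@@H]1C | intermediate (not isolated)
46 | 3β-benzoyloxy-8β-[(2R,3R)-2,3-dimethyloxirane-2-carbonyloxy]germacra-1(10)E,4Z,11(13)-trien-6α,12-olide | C=C1C(=O)O[C@@H]2/C=C(/C)[C@@H](OC(=O)c3ccccc3)C/C=C(\C)C[C@@H](OC(=O)[C@]3(C)O[C@@H]3C)[C@@H]12 | intermediate
47 | CNP0324463.6, the 1β,10α-epoxide of 46 | C=C1C(=O)O[C@@H]2/C=C(/C)[C@@H](OC(=O)c3ccccc3)C[C@H]3O[C@]3(C)C[C@@H](OC(=O)[C@]3(C)O[C@@H]3C)[C@@H]12 | target

**Step count:** 30 steps in total. Longest linear sequence: 24 steps from (R)-carvone (steps 1–10, 14–25, 29, 30); the side branches are steps 11–13 and 26–28.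

**Steps most likely to fail**

Step 19. The rearrangement may leak through the other chair or a boat-shaped array, because the productive chair carries the axial PMB-oxy group on C3 and a 1,3-diaxial contact between the 10β-vinyl and 8β-silyloxy groups; the enolate may also lose PMB-oxide by β-elimination before it is triflated. Either erodes the 4Z/1(10)E geometry, the C3 configuration or the mass balance. Fallback: the ring expansion is moved in front of the C8 epimerisation. It sets out from 25, whose reacting chair has every ring substituent except O5 and the vinyl group equatorial. KH/18-crown-6 gives the potassium alkoxide F1, which rearranges to the potassium enolate F2, and PhNTf2 gives the 8α-silyloxy enol triflate F3. Pd(OAc)2/PPh3/HCO2H/n-Bu3N reduction gives the 8α-silyloxy diene F4 and Bu4NF the 8α-alcohol F5. Mitsunobu inversion with chloroacetic acid (PPh3, diisopropyl azodicarboxylate) gives the 8β-chloroacetate F6, K2CO3/MeOH the 8β-alcohol F7, and t-BuMe2SiOSO2CF3/2,6-lutidine returns to the route at 33.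

Step 14. The basic alkenyl metal may enolise the hindered ketone, or attack may follow the axial trajectory and give the trans-dialkenyl carbinol, which cannot reach the Z,E-diene. Fallback: the addition is run on the unprotected ketol. It sets out from 16 and the cerium reagent 24 (from 22). The first equivalent of 24 converts 16 into the cerium alkoxide F8, in which the metal bridges O6 and the carbonyl oxygen. A second equivalent adds to this rigid five-membered chelate from the face of H6 (the known cis-diol selectivity of additions to cyclic α-ketols) to give the 5α,6α-diol F9. Selective MOM protection of the secondary hydroxyl (MOMCl, i-Pr2NEt) returns to the route at 25.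

Step 4. The deprotonation may not be fully γ-selective (competing enolisation towards C6 or carbonyl addition of the Grignard reagent), which would misplace the oxygen introduced in step 5. Fallback: direct allylic C–H oxidation. It sets out from 5: Pd(OH)2/C with t-BuOOH and K2CO3 in CH2Cl2 oxidises the C8 methylene to the ene-dione F10. Luche reduction (NaBH4, CeCl3·7H2O, MeOH, −78 °C) of the less hindered C8 carbonyl by axial hydride attack gives the equatorial 8α-alcohol and returns to the route at 10.

**Further compounds**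
F1 | step 19 | potassium alkoxide of 25 | C=C(COCOC)[C@H]1[C@H](OCOC)[C@@]([O-])(/C(C)=C\OCc2ccc(OC)cc2)[C@@](C)(C=C)C[C@@H]1O[Si](C)(C)C(C)(C)C.[K+]
F2 | step 19 | ten-membered potassium enolate, 8α-OTBS | C=C(COCOC)[C@H]1[C@H](OCOC)/C([O-])=C(/C)[C@@H](OCc2ccc(OC)cc2)C/C=C(\C)C[C@@H]1O[Si](C)(C)C(C)(C)C.[K+]
F3 | step 19 | 8α-silyloxy enol triflate (8-epimer of 32) | C=C(COCOC)[C@H]1[C@H](OCOC)/C(OS(=O)(=O)C(F)(F)F)=C(/C)[C@@H](OCc2ccc(OC)cc2)C/C=C(\C)C[C@@H]1O[Si](C)(C)C(C)(C)C
F4 | step 19 | 8α-silyloxy diene (8-epimer of 33) | C=C(COCOC)[C@H]1[C@H](OCOC)/C=C(/C)[C@@H](OCc2ccc(OC)cc2)C/C=C(\C)C[C@@H]1O[Si](C)(C)C(C)(C)C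
F5 | step 19 | 8α-alcohol | C=C(COCOC)[C@H]1[C@H](OCOC)/C=C(/C)[C@@H](OCc2ccc(OC)cc2)C/C=C(\C)C[C@@H]1O
F6 | step 19 | 8β-chloroacetate | C=C(COCOC)[C@H]1[C@H](OCOC)/C=C(/C)[C@@H](OCc2ccc(OC)cc2)C/C=C(\C)C[C@H]1OC(=O)CCl
F7 | step 19 | 8β-alcohol | C=C(COCOC)[C@H]1[C@H](OCOC)/C=C(/C)[C@@H](OCc2ccc(OC)cc2)C/C=C(\C)C[C@H]1O
F8 | step 14 | cerium alkoxide of 16 | C=C(COCOC)[C@H]1[C@H](O[Ce](Cl)Cl)C(=O)[C@@](C)(C=C)C[C@@H]1O[Si](C)(C)C(C)(C)C
F9 | step 14 | 5α,6α-diol | C=C(COCOC)[C@H]1[C@H](O)[C@@](O)(/C(C)=C\OCc2ccc(OC)cc2)[C@@](C)(C=C)C[C@@H]1O[Si](C)(C)C(C)(C)C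
F10 | step 4 | ene-dione (C5, C8 dione) | C=C(COCOC)[C@H]1CC(=O)C(C)=CC1=O
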